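If each G costs one Z and one X, you can count half-lives in this flask with a single number read from the runs.

common to all: J 3.3 µM
- dawn: Z 5 mM; X 6.5 mM; the very flask that is asked about, followed so far
- midnight: Z 5 mM; X 3.2 mM; run made earlier
- flask: Z 5.0 mM; X 6.50 mM; time 2.5 min

| run | time / s | L / % | G / % |
|---|---|---|---|
| dawn | 10.0 | 4 | 9 |
| dawn | 15.0 | 1 | 12 |
| dawn | 25.0 | 2 | 25 |
| dawn | 30.0 | 0 | 34 |
| midnight | 10.0 | 0 | 0 |
| midnight | 12.0 | 0 | 4 |
| midnight | 20.0 | 0 | 11 |
| midnight | 30.0 | 0 | 17 |
| midnight | 50.0 | 1 | 28 |
| midnight | 60.0 | 2 | 31 |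

(readings scatter by 2 percentage points)

* amount of L in the flask at 2.5 min, in percent of the Z charged
* amount of G in the flask at 2.5 min, in percent of the Z charged
* amount of Z in the flask at 2.5 min, in percent of the Z charged
* concentration of X at 2.5 min, in mM

1. X. By hand, more [X] gives a faster rate. The dawn run has 2.03 times the [X] of the midnight run. From 10.0 s to 30.0 s it gains 25 percentage points of G, more than the 17 points of midnight.

2. Z. Neither run changes the charge of Z. By hand, I take the rate as proportional to [Z] as well. Define κ, the pair constant, as the rate of G divided by [Z][X]. From 30.0 s to 60.0 s, midnight gains 14 points, at a mean [Z] of 3.80 mM and a mean [X] of 2.00 mM. So κ reads 3.07 M⁻¹ s⁻¹, with the scatter of those readings. The half-life of either partner is then ln(2) divided by κ times the other's concentration.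

3. J. Both runs charge 3.3 µM, so κ belongs to that charge.

4. Time. Midnight shows 0% G at 10.0 s, so I count from there, which leaves 140 s. My own reckoning for the flask gives [Z] of 1.02 mM, or 20.3% of the charge, and [X] of 2.52 mM.

5. The forecast says L 10%, G 85%, Z 5% and X 1.2 mM, reading the rate as “first order in X and about zero order in Z”. It parts from my reckoning on Z and X.

6. The flask gives L 2.73%, G 82.1%, Z 15.2% and X 2.26 mM.

    Z + X + Q → Q + G (k = 1.20 × 10⁶ M⁻² s⁻¹)
    J → Q (k = 0.0700 s⁻¹)
    Z + X → L (k = 0.0970 M⁻¹ s⁻¹)

7. At 2.50 min the step through Q uses X 41 times as fast as Z + X → L. The half-life of Z by Z + X → L alone is 18 min, long against 2.5 min. At the final [X], κ gives Z a half-life of 1.67 min, against 1.3 min from the constants. In the neighbour flask with 20 mM of Z, X is the limiting reagent, and the reckoning of step 4, with [Z] falling as X is used, leaves [X] of 0.0133 mM, which is 8.94 halvings. That flask keeps 0.0392% of its X, which is 11.3 halvings.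

Readings and results stem from a simulated flask on assumed constants, noise included.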